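How much of the substrate has reacted at 40 min, and what is the pH then?

substrate 0.031 M; acid 0.0930 mM; time 40 min

    target ⇌ isomer of the product (K1 = 1.4, k1 = 1.0 × 10⁻⁴ /s)
    substrate → weak acid + target (k2 = 1.1 × 10⁻⁴ /s)
    substrate + acid → weak acid + acid + target (k3 = 4.9 /M/s)
    weak acid ⇌ conjugate base + acid, settled at all times (K4 = 6.3 × 10⁻⁷ M)
    substrate ⇌ dormant form (K5 = 2.8, k5 = 0.0012 /s)

* part of the substrate that has reacted at 40 min
* pH of the solution at 40 min

- acid is the free proton; pH is minus the decimal logarithm of its molar concentration
- what has gone from substrate into another species counts as reacted, even if it can come back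
- run time (flask): 40 min

*Who takes the substrate first?* The parking step into the dormant form: its forward half-life of 9.6 min is shorter than the 25 min of the acid-catalysed step at the charge and the 110 min of the uncatalysed step.

*Can acid change that?* The catalysed step is pseudo-first-order in substrate, so it matches forward parking at the crossing acid, the parking constant over the catalytic constant, 0.245 mM. The charge of 0.0930 mM lies below it.

*But the run makes acid. Does it cross?* If the whole substrate charge became weak acid, the dissociation balance would give a ceiling of 0.194 mM, still below the crossing. So in this flask I expect the forward rate of parking to stay faster than that of the catalysed step, though dormant form can return.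

*So what is left at 40 min?* Dormant form returns with 4.29 × 10⁻⁴ /s. With [acid] held at 0.143 mM, the mean of charge and ceiling, substrate goes onward with 8.13 × 10⁻⁴ /s. The two linked pools then have a slow root of 1.52 × 10⁻⁴ /s and a fast root of 0.00229 /s. Keeping the slow mode and dropping the fast one leaves 8.98 % of the substrate, so I commit to 91.0 % reacted. The same slow mode gives 0.0161 M of weak acid and [acid] of 0.158 mM.

The forecast gives 89 % and pH 3.81, citing “fast parking into the dormant form”, and its conversion stands a little below mine.

The flask gives 90.2 % and pH 3.81, with forward catalysed over forward parking at 0.63 at 40.0 min, its [acid] still under the crossing. The neighbour flask charged with 2.3 × 10⁻⁴ M starts at 0.939 of the crossing, but its ceiling of 0.296 mM lies above it. With mean [acid] of 0.263 mM, its onward constant is 0.00140 /s and its slow root 2.13 × 10⁻⁴ /s, so I reckon 4.97 % of its substrate left. Simulated, that neighbour reaches [acid] of 0.277 mM at 40.0 min, past the crossing, and ends with 5.1 % of its substrate left and 94.9 % reacted.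

The constants used here stand for no real mixture; what happens was integrated by code.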